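The route rests on cutting the oxolane C2–C3 bond. C2 bears the ring oxygen O1 and an aryl group, so it can be an aryl oxocarbenium carbon; C3 bears the CH2OH carbon, a reduced aldehyde whose enol is the nucleophile; O1–C5–C4 tethers the two. A chiral-anion-paired silylium catalyst ionises a racemic seven-membered enol acetal (a 4,5-dihydro-1,3-dioxepine) and the ion pair recloses by an O-to-C 1,3-shift, forming the oxolane ring, the C2–C3 bond and both stereocentres in one enantioconvergent operation. The precursor carries the future C4 aroyl group as an exocyclic TBS enol ether, so C4 stays trigonal until the end.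

Key step: step 6

Remarks
- Ar = 3,4,5-trimethoxyphenyl. Oxolane locants are O1, C2 (Ar), C3 (CH2OH), C4 (ArCO), C5. Dioxepine locants carry a prime and map as C2′→C2, O3′→O1, C4′→C5, C5′→C4, C6′→C3, C7′→formyl carbon.
- Assumption: the exocyclic enol-ether geometry of 9–12 is drawn E (silyloxy on the side of the ring CH=). That double bond is cleared in step 7, so the other isomer would serve equally.
- Assumption: which antipode of the catalyst leads to the (2S,3R) aldehyde cannot be predicted and is fixed by a first screen; the route is written for that antipode.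

Step 1
Reactants: 1 but-2-yne-1,4-diol
Product: 3 (E)-2-iodobut-2-ene-1,4-diol (CH2OH groups cis), via vinylstannane 2 (not isolated)
Conditions: Bu3SnH, PdCl2(PPh3)2 (2 mol %), THF, rt; then I2, CH2Cl2, 0 °C
Reagents that add atoms: iodine, II
Why: Palladium-catalysed hydrostannation adds Sn–H syn across the symmetrical alkyne (no regiochemical issue), which places the two CH2OH groups cis, and iododestannylation proceeds with retention, so the alkene geometry needed for a seven-membered acetal is fixed by a stereospecific syn addition.

Step 2
Reactants: 3 (E)-2-iodobut-2-ene-1,4-diol; 4 3,4,5-trimethoxybenzaldehyde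
Product: 5 5-iodo-2-(3,4,5-trimethoxyphenyl)-4,7-dihydro-1,3-dioxepine (racemic)
Conditions: p-TsOH·H2O (1 mol %), toluene, reflux, Dean–Stark
Reagents that add atoms: none
Why: Acid-catalysed acetalisation driven by azeotropic removal of water should close the 4,7-dihydro-1,3-dioxepine because the cis alkene holds both hydroxyls in reach, the vinyl iodide is inert to acid, and the acetal stereocentre forms as a racemate, which is all the key step needs.

Step 3
Reactants: 5 5-iodo-2-(3,4,5-trimethoxyphenyl)-4,7-dihydro-1,3-dioxepine; 4 3,4,5-trimethoxybenzaldehyde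
Product: 7 [2-(3,4,5-trimethoxyphenyl)-4,7-dihydro-1,3-dioxepin-5-yl](3,4,5-trimethoxyphenyl)methanol (mixture of racemic diastereomers), via vinyllithium 6 (not isolated)
Conditions: t-BuLi (2.0 equiv), Et2O, −78 °C; then 4, THF, −78 °C; H2O
Reagents that add atoms: none
Why: Iodine–lithium exchange on a vinyl iodide is fast and irreversible with two equivalents of t-BuLi, the 2-lithioallyl ether is stable to β-alkoxide loss at −78 °C, and 1,2-addition to the aldehyde gives the allylic alcohol, whose carbinol configuration is irrelevant because it is oxidised next.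

Step 4
Reactants: 7 [2-(3,4,5-trimethoxyphenyl)-4,7-dihydro-1,3-dioxepin-5-yl](3,4,5-trimethoxyphenyl)methanol
Product: 8 [2-(3,4,5-trimethoxyphenyl)-4,7-dihydro-1,3-dioxepin-5-yl](3,4,5-trimethoxyphenyl)methanone (racemic)
Conditions: activated MnO2 (10 equiv), CH2Cl2, rt
Reagents that add atoms: none
Why: Manganese dioxide oxidation of an alcohol that is both allylic and benzylic is neutral and heterogeneous, so the acid-labile acetal and the electron-rich arenes should survive, and it removes the carbinol stereocentre to leave one racemic enone.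

Step 5
Reactants: 8 [2-(3,4,5-trimethoxyphenyl)-4,7-dihydro-1,3-dioxepin-5-yl](3,4,5-trimethoxyphenyl)methanone
Product: 10 (E)-5-[(tert-butyldimethylsilyloxy)(3,4,5-trimethoxyphenyl)methylidene]-2-(3,4,5-trimethoxyphenyl)-4,5-dihydro-1,3-dioxepine (racemic), via potassium dienolate 9 (not isolated)
Conditions: TBSCl (1.5 equiv), then KHMDS (1.2 equiv), THF, −78 °C; Et3N, pH 7 buffer; Et3N-deactivated silica
Reagents that add atoms: tert-butyldimethylsilyl chloride, CC(C)(C)[Si](C)(C)Cl
Why: The aryl ketone has no α′-hydrogen, so the hindered amide base should remove a γ-hydrogen at C7′ (vinylogous enolisation) to give the extended dienolate, which the silyl chloride already present traps on oxygen (O-silylation of a potassium enolate) before β-alkoxide loss can set in, converting the 4,7-dihydro ring into the 4,5-dihydro enol acetal and the ketone into the exocyclic silyl enol ether in one operation.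

Step 6
Reactants: 10 (E)-5-[(tert-butyldimethylsilyloxy)(3,4,5-trimethoxyphenyl)methylidene]-2-(3,4,5-trimethoxyphenyl)-4,5-dihydro-1,3-dioxepine (racemic)
Product: 12 [(2S,3S,E)-4-[(tert-butyldimethylsilyloxy)(3,4,5-trimethoxyphenyl)methylidene]-2-(3,4,5-trimethoxyphenyl)oxolan-3-yl]methanol (2,3-cis), via silyl enol ether aldehyde 11 (not isolated)
Conditions: chiral imidodiphosphorimidate (IDPi) acid (5 mol %, presilylated with methallyl-TMS), toluene (0.02 M), −78 °C; then DIBAL-H (1.5 equiv), −78 °C; Rochelle salt
Reagents that add atoms: none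
Why: Proposed new method: the silylium ion pair R3Si+ X*− (X*− = chiral IDPi anion) silylates the enol-ether oxygen O1′ of 10, the C2′–O1′ bond ionises (O1′ departs as a conjugated silyl dienol ether and leaves the better, O-alkyl aryl oxocarbenium ion ArCH=O3′+), the enol carbon C6′ bonds to C2′ and the silyl group passes from the new formyl oxygen back to X*−, a net 1,3-shift of C2′ from oxygen to carbon; the closest known reactions are the Lewis-acid-induced (Petasis–Ferrier-type) contraction of 4,5-dihydro-1,3-dioxepines to oxolane-3-carbaldehydes and counter-anion-directed silylium catalysis of silyl enol ether additions to oxocarbenium ions. The oxolane closes in a 5-(enolexo)-endo-trig mode (the C2′=O3′+ acceptor lies inside the new ring, the C6′=C7′ enol bond outside), which the cationic acceptor makes feasible, whereas attack through C5′ would close an oxetane and attack through the silyloxy-bearing carbon would be a 5-(enolendo) closure onto a fully substituted centre. Oxolane C2 (S) is set by the face of the planar oxocarbenium ion that the confined chiral anion leaves open to C6′, and because both enantiomers of 10 ionise to the same tethered cation the racemate should converge on one enantiomer, provided rotation about O3′–C4′ in the ion pair (or reversible ionisation) is faster than C–C bond formation. Oxolane C3 (R in 11) is set relative to C2 by kinetically controlled collapse of the ring-fixed (Z)-enol ether onto the (E)-oxocarbenium ion in a compact ion pair, which in this rearrangement class should favour the 2,3-cis aldehyde at −78 °C. The step therefore needs enantiofacial selectivity (catalyst), cis over trans (low temperature, no equilibration) and C6′ over other nucleophilic sites (tether length), and the exocyclic TBS enol ether secures the rest by keeping the future C4 trigonal so that no third stereocentre is made. DIBAL-H added to the cold mixture should reduce the formyl group of 11, which is epimerisable at C3 and could move its double bond into conjugation, before either happens, and it leaves the silyl enol ether untouched.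

Step 7
Reactants: 12 [(2S,3S,E)-4-[(tert-butyldimethylsilyloxy)(3,4,5-trimethoxyphenyl)methylidene]-2-(3,4,5-trimethoxyphenyl)oxolan-3-yl]methanol
Product: 14 [(2S,3S,4R)-3-(hydroxymethyl)-2-(3,4,5-trimethoxyphenyl)oxolan-4-yl](3,4,5-trimethoxyphenyl)methanone (2,3-cis, 3,4-trans; target), via C4-epimeric ketone mixture 13 (not isolated)
Conditions: TBAF (1.1 equiv), AcOH (1.1 equiv), THF, 0 °C; then DBU (0.2 equiv), rt
Reagents that add atoms: none
Why: Fluoride desilylation of the enol ether and protonation give the ketone without any need for facial control at C4, because catalytic amidine base then equilibrates this only acidic stereocentre through the enolate to the thermodynamically preferred 3,4-trans ketone, while C2 and C3 carry no acidic hydrogen and the C5–O1 bond lies close to the nodal plane of the exocyclic enolate, so ring-opening β-elimination (the reverse of a 5-endo-trig oxa-Michael closure) should be slow.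

Compound list
1 | but-2-yne-1,4-diol | OCC#CCO | starting material
2 | (E)-2-(tributylstannyl)but-2-ene-1,4-diol | CCCC[Sn](CCCC)(CCCC)/C(CO)=C/CO | intermediate (not isolated)
3 | (E)-2-iodobut-2-ene-1,4-diol | OC/C(I)=C\CO | intermediate
4 | 3,4,5-trimethoxybenzaldehyde | COc1cc(C=O)cc(OC)c1OC | starting material
5 | 5-iodo-2-(3,4,5-trimethoxyphenyl)-4,7-dihydro-1,3-dioxepine (racemic) | COc1cc(C2OCC=C(I)CO2)cc(OC)c1OC | intermediate
6 | [2-(3,4,5-trimethoxyphenyl)-4,7-dihydro-1,3-dioxepin-5-yl]lithium | COc1cc(C2OCC=C([Li])CO2)cc(OC)c1OC | intermediate (not isolated)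
7 | [2-(3,4,5-trimethoxyphenyl)-4,7-dihydro-1,3-dioxepin-5-yl](3,4,5-trimethoxyphenyl)methanol (diastereomer mixture, racemic) | COc1cc(C(O)C2=CCOC(c3cc(OC)c(OC)c(OC)c3)OC2)cc(OC)c1OC | intermediate
8 | [2-(3,4,5-trimethoxyphenyl)-4,7-dihydro-1,3-dioxepin-5-yl](3,4,5-trimethoxyphenyl)methanone (racemic) | COc1cc(C(=O)C2=CCOC(c3cc(OC)c(OC)c(OC)c3)OC2)cc(OC)c1OC | intermediate
9 | potassium (E)-(3,4,5-trimethoxyphenyl)[2-(3,4,5-trimethoxyphenyl)-1,3-dioxepin-5(4H)-ylidene]methanolate (racemic) | [K+].[O-]/C(c1cc(OC)c(OC)c(OC)c1)=C1/COC(c2cc(OC)c(OC)c(OC)c2)OC=C1 | intermediate (not isolated)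
10 | (E)-5-[(tert-butyldimethylsilyloxy)(3,4,5-trimethoxyphenyl)methylidene]-2-(3,4,5-trimethoxyphenyl)-4,5-dihydro-1,3-dioxepine (racemic; key-step precursor) | CC(C)(C)[Si](C)(C)O/C(c1cc(OC)c(OC)c(OC)c1)=C1/COC(c2cc(OC)c(OC)c(OC)c2)OC=C1 | intermediate
11 | (2S,3R,E)-4-[(tert-butyldimethylsilyloxy)(3,4,5-trimethoxyphenyl)methylidene]-2-(3,4,5-trimethoxyphenyl)oxolane-3-carbaldehyde (2,3-cis; key-step product, the 4-aroyl group carried as its TBS enol ether) | CC(C)(C)[Si](C)(C)O/C(c1cc(OC)c(OC)c(OC)c1)=C1/CO[C@H](c2cc(OC)c(OC)c(OC)c2)[C@@H]1C=O | intermediate (not isolated)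
12 | [(2S,3S,E)-4-[(tert-butyldimethylsilyloxy)(3,4,5-trimethoxyphenyl)methylidene]-2-(3,4,5-trimethoxyphenyl)oxolan-3-yl]methanol | CC(C)(C)[Si](C)(C)O/C(c1cc(OC)c(OC)c(OC)c1)=C1/CO[C@H](c2cc(OC)c(OC)c(OC)c2)[C@@H]1CO | intermediate
13 | [(2S,3S)-3-(hydroxymethyl)-2-(3,4,5-trimethoxyphenyl)oxolan-4-yl](3,4,5-trimethoxyphenyl)methanone, mixture of C4 epimers | COc1cc(C(=O)C2CO[C@H](c3cc(OC)c(OC)c(OC)c3)[C@@H]2CO)cc(OC)c1OC | intermediate (not isolated)
14 | [(2S,3S,4R)-3-(hydroxymethyl)-2-(3,4,5-trimethoxyphenyl)oxolan-4-yl](3,4,5-trimethoxyphenyl)methanone | COc1cc(C(=O)[C@H]2CO[C@H](c3cc(OC)c(OC)c(OC)c3)[C@@H]2CO)cc(OC)c1OC | target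

Total step count: 7. Longest linear sequence: 7 steps (1 → 14); aldehyde 4 enters twice, in steps 2 and 3.

Steps most likely to fail

Step 6 (new method). It may fail through a racemic background rearrangement, through poor discrimination of the oxocarbenium faces by the anion, through C–C bond formation outrunning loss of the acetal's configuration (incomplete convergence), or through protodesilylation of the dienol ether by adventitious acid. The fallback uses known chemistry and sets out from 10: the established achiral Lewis-acid contraction of 4,5-dihydro-1,3-dioxepines (BF3·OEt2 or TMSOTf, 10 mol %, CH2Cl2, −78 °C) with the same in-pot DIBAL-H reduction should give the 2,3-cis alcohol as a racemate. This passes through 11 and the enantiomeric aldehyde F1 (not isolated) and delivers 12 together with the enantiomeric alcohol F2. Lipase-catalysed kinetic resolution (immobilised Candida antarctica lipase B or Pseudomonas cepacia lipase, vinyl acetate, MTBE, rt, the enzyme chosen so that the unwanted enantiomer reacts) should convert F2 into the acetate of the unwanted enantiomer F3, which is separated by chromatography from unreacted 12. The route is rejoined at 12.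

Step 5. It may fail through expulsion of the β-alkoxide O3′ from the dienolate, through addition of the amide base to the enone, or through formation of a mixture of enol-ether geometries. The fallback sets out from 8 and reverses the order of events by soft enolisation: TBSOTf with excess Et3N in CH2Cl2 at −78 → 0 °C silylates the carbonyl oxygen first, and the amine then removes the γ-hydrogen from the resulting O-silylated cation, so that no anionic dienolate is ever present; the excess amine keeps the silyl triflate from ionising the acetal. It makes no new compound (F0) and comes back to the route directly at 10.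

Step 7. It may fail through an unfavourable C4 equilibrium if the 3,4-cis epimer is drained as a cis-fused bicyclic hemiketal with the neighbouring CH2OH, or through base-induced ring opening. The fallback sets out from 12: acetylation (Ac2O, pyridine, DMAP, CH2Cl2) gives the silyl enol ether acetate F4; TBAF/AcOH followed by catalytic DBU, as in step 7, gives first the C4-epimeric keto acetate mixture F5 (not isolated) and then the 3,4-trans keto acetate F6, now without a free hydroxyl that could form a hemiketal. Lipase-mediated methanolysis (Candida antarctica lipase B, MeOH, MTBE, rt), neutral and therefore non-epimerising, removes the acetate, and the route is rejoined at 14.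

Further compounds
F1 | step 6 | (2R,3S,E)-4-[(tert-butyldimethylsilyloxy)(3,4,5-trimethoxyphenyl)methylidene]-2-(3,4,5-trimethoxyphenyl)oxolane-3-carbaldehyde (enantiomer of 11, not isolated) | CC(C)(C)[Si](C)(C)O/C(c1cc(OC)c(OC)c(OC)c1)=C1/CO[C@@H](c2cc(OC)c(OC)c(OC)c2)[C@H]1C=O
F2 | step 6 | [(2R,3R,E)-4-[(tert-butyldimethylsilyloxy)(3,4,5-trimethoxyphenyl)methylidene]-2-(3,4,5-trimethoxyphenyl)oxolan-3-yl]methanol (enantiomer of 12) | CC(C)(C)[Si](C)(C)O/C(c1cc(OC)c(OC)c(OC)c1)=C1/CO[C@@H](c2cc(OC)c(OC)c(OC)c2)[C@H]1CO
F3 | step 6 | [(2R,3R,E)-4-[(tert-butyldimethylsilyloxy)(3,4,5-trimethoxyphenyl)methylidene]-2-(3,4,5-trimethoxyphenyl)oxolan-3-yl]methyl acetate | CC(C)(C)[Si](C)(C)O/C(c1cc(OC)c(OC)c(OC)c1)=C1/CO[C@@H](c2cc(OC)c(OC)c(OC)c2)[C@H]1COC(C)=O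
F0 | step 5 | none | none
F4 | step 7 | [(2S,3S,E)-4-[(tert-butyldimethylsilyloxy)(3,4,5-trimethoxyphenyl)methylidene]-2-(3,4,5-trimethoxyphenyl)oxolan-3-yl]methyl acetate | CC(C)(C)[Si](C)(C)O/C(c1cc(OC)c(OC)c(OC)c1)=C1/CO[C@H](c2cc(OC)c(OC)c(OC)c2)[C@@H]1COC(C)=O
F5 | step 7 | [(2S,3S)-4-(3,4,5-trimethoxybenzoyl)-2-(3,4,5-trimethoxyphenyl)oxolan-3-yl]methyl acetate, mixture of C4 epimers (not isolated) | COc1cc(C(=O)C2CO[C@H](c3cc(OC)c(OC)c(OC)c3)[C@@H]2COC(C)=O)cc(OC)c1OC
F6 | step 7 | [(2S,3S,4R)-4-(3,4,5-trimethoxybenzoyl)-2-(3,4,5-trimethoxyphenyl)oxolan-3-yl]methyl acetate | COc1cc(C(=O)[C@H]2CO[C@H](c3cc(OC)c(OC)c(OC)c3)[C@@H]2COC(C)=O)cc(OC)c1OC
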